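**Strategy.** The cyclohexene is closed by joining its allylic CH2 (C1) to the ring CH that carries the side chain (C6). C6 is read as the α-carbon of an aldehyde (C7, later the alkene carbon), and the ring array C1H2–C2H=C3(CH2OH) as the 1,4-opened form of a 2-vinyloxirane. One amine/palladium dual-catalytic step joins the enamine carbon to the π-allyl terminus: it closes the ring, places the C2=C3 alkene, frees the C15 hydroxyl and sets C6. The precursor is an acyclic 4-silyloxy-4-(2-vinyloxiranyl)butanal. Homologation to an alkyne and a ruthenium-catalysed alkene–alkyne coupling then attach the side chain.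

Key step: step 6

Remark on numbering: ring atoms are C1 (allylic CH2), C2=C3, C4 (CH–O), C5, C6 (CH bearing the side chain); C7 is the side-chain carbon on C6, C14 its methylene, C15 the CH2O carbon on C3, C8–C12 the rest of the side chain.
Assumption: 4-(tert-butyldimethylsilyloxy)butanal, chloroprene and (S)-2-methylglycidol are bought.
Assumption: the titanium/tartrate resolution follows its usual sense (L-(+)-tartrate consumes the (S)-carbinol and gives the erythro epoxy alcohol); the epoxide carbon is a throw-away centre that becomes sp2 in step 6.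

Step 1
Reactants: 1 4-(tert-butyldimethylsilyloxy)butanal; 2 chloroprene (2-chlorobuta-1,3-diene)
Product: 4 rac-7-(tert-butyldimethylsilyloxy)-3-methylidenehept-1-en-4-ol, via buta-1,3-dien-2-ylmagnesium chloride 3 (not isolated)
Conditions: 2, Mg, ZnCl2 (cat.), BrCH2CH2Br (cat.), THF, reflux; then 1, −78 → 0 °C; aq. NH4Cl
Reagents that add atoms: none
Why: Grignard addition of the 2-dienylmagnesium reagent to the aldehyde at low temperature should give the racemic 2-(1-hydroxyalkyl)butadiene, whose carbinol centre is resolved in step 2.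

Step 2
Reactants: 4 rac-7-(tert-butyldimethylsilyloxy)-3-methylidenehept-1-en-4-ol
Product: 5 (1S)-4-(tert-butyldimethylsilyloxy)-1-[(2R)-2-vinyloxiran-2-yl]butan-1-ol
Conditions: Ti(OiPr)4 (10 mol %), L-(+)-diisopropyl tartrate (15 mol %), t-BuOOH (0.45 equiv), 4 Å MS, CH2Cl2, −20 °C
Reagents that add atoms: tert-butyl hydroperoxide, CC(C)(C)OO
Why: Sharpless asymmetric epoxidation run as a kinetic resolution below half conversion should epoxidise only the hydroxyl-directed 1,1-disubstituted alkene of the fast-reacting (S)-carbinol, fixing the later C4 centre and leaving (R)-4 to be separated.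

Step 3
Reactants: 5 (1S)-4-(tert-butyldimethylsilyloxy)-1-[(2R)-2-vinyloxiran-2-yl]butan-1-ol
Product: 6 (2R)-2-[(1S)-1,4-bis(tert-butyldimethylsilyloxy)butyl]-2-vinyloxirane
Conditions: TBSCl, imidazole, DMAP (cat.), DMF, rt
Reagents that add atoms: tert-butyldimethylsilyl chloride, CC(C)(C)[Si](C)(C)Cl
Why: Imidazole-promoted silylation masks the secondary alcohol so that it can neither add to the π-allyl unit nor form a lactol in step 6, and the weak base avoids Payne rearrangement of the epoxy alcohol.

Step 4
Reactants: 6 (2R)-2-[(1S)-1,4-bis(tert-butyldimethylsilyloxy)butyl]-2-vinyloxirane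
Product: 7 (4S)-4-(tert-butyldimethylsilyloxy)-4-[(2R)-2-vinyloxiran-2-yl]butan-1-ol
Conditions: TBAF (1.1 equiv), AcOH (1.1 equiv), THF, 0 °C → rt
Reagents that add atoms: none
Why: Buffered fluoride desilylation should cleave the unhindered primary silyl ether well before the secondary one, which is shielded by the neighbouring quaternary epoxide carbon, and it spares the acid-labile vinyl epoxide.

Step 5
Reactants: 7 (4S)-4-(tert-butyldimethylsilyloxy)-4-[(2R)-2-vinyloxiran-2-yl]butan-1-ol
Product: 8 (4S)-4-(tert-butyldimethylsilyloxy)-4-[(2R)-2-vinyloxiran-2-yl]butanal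
Conditions: Dess–Martin periodinane, NaHCO3, CH2Cl2, 0 °C → rt
Reagents that add atoms: none
Why: Dess–Martin oxidation under bicarbonate buffer stops at the aldehyde and is mild enough for the vinyl epoxide.

Step 6
Reactants: 8 (4S)-4-(tert-butyldimethylsilyloxy)-4-[(2R)-2-vinyloxiran-2-yl]butanal
Product: 10 (1S,5S)-5-(tert-butyldimethylsilyloxy)-4-(hydroxymethyl)cyclohex-3-ene-1-carbaldehyde, via enamine 9 (not isolated)
Conditions: Pd(PPh3)4 (5 mol %), (S)-α,α-diphenylprolinol trimethylsilyl ether (20 mol %), DMSO (0.01 M), rt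
Reagents that add atoms: none
Why: The aldehyde condenses with the amine to the (E)-enamine 9 while zerovalent palladium opens the 2-vinyloxirane with inversion to an alkoxide-bearing π-allylpalladium unit over C1–C2–C3; the enamine carbon C6 attacks the unsubstituted terminus C1 anti to palladium, and the water of condensation hydrolyses the iminium, returning both catalysts and leaving the alkoxide as the free CH2OH. The closest known reaction type is the amine/palladium dual-catalytic intramolecular Tsuji–Trost α-allylation of aldehydes, here fed by the palladium-catalysed 1,4-opening of a vinyl epoxide by a soft carbon nucleophile. The six-membered carbocycle closes with the enamine double bond outside the ring and the whole allyl unit inside it (6-endo with respect to the allyl unit), which needs the anti-configured π-allyl reached by π–σ–π isomerisation and places the C2=C3 alkene cis in the ring. The new stereocentre C6 is set by the catalyst: its diphenyl(silyloxy)methyl group shields the Re face of the enamine, so C1 should bond to the Si face and give (S)-C6, cis to the C4 silyloxy group, and the α-branched product should not readily re-form an enamine with this hindered amine. The step needs regioselectivity for C1 over C3, secured because attack at the oxygenated terminus would close a cyclobutane, and C- over O-alkylation, secured by the silyl ether on C4 and by high dilution against intermolecular paths.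

Step 7
Reactants: 10 (1S,5S)-5-(tert-butyldimethylsilyloxy)-4-(hydroxymethyl)cyclohex-3-ene-1-carbaldehyde
Product: 11 [(4S,6S)-6-(tert-butyldimethylsilyloxy)-4-ethynylcyclohex-1-en-1-yl]methanol
Conditions: dimethyl (1-diazo-2-oxopropyl)phosphonate, K2CO3, MeOH, 0 °C → rt
Reagents that add atoms: dimethyl (1-diazo-2-oxopropyl)phosphonate, COP(=O)(OC)C(=[N+]=[N-])C(C)=O
Why: Ohira–Bestmann (Seyferth–Gilbert) homologation converts the aldehyde into the terminal alkyne through an alkylidene carbene, and the mild carbonate base at 0 °C should leave the α-stereocentre and the silyl ether in place.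

Step 8
Reactants: 12 (S)-2-methylglycidol
Product: 13 (2R)-2-methylpent-4-ene-1,2-diol
Conditions: CH2=CHMgBr (3 equiv), CuI (10 mol %), THF, −30 → 0 °C; aq. NH4Cl
Reagents that add atoms: vinylmagnesium bromide, C=C[Mg]Br
Why: Copper-catalysed Grignard opening of the epoxide at its unsubstituted CH2 terminus leaves the quaternary stereocentre untouched, the change from (S) to (R) being only a change of CIP priorities.

Step 9
Reactants: 11 [(4S,6S)-6-(tert-butyldimethylsilyloxy)-4-ethynylcyclohex-1-en-1-yl]methanol; 13 (2R)-2-methylpent-4-ene-1,2-diol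
Product: 14 (2R,3E)-6-[(1S,5S)-5-(tert-butyldimethylsilyloxy)-4-(hydroxymethyl)cyclohex-3-en-1-yl]-2-methylhepta-3,6-diene-1,2-diol
Conditions: [CpRu(MeCN)3]PF6 (10 mol %), acetone, rt
Reagents that add atoms: none
Why: Ruthenium-catalysed alkene–alkyne coupling (formal Alder-ene reaction through a ruthenacyclopentene) should join the internal alkyne carbon C7 to the terminal alkene carbon C8 and, after β-hydride elimination of an allylic hydrogen, give the branched 1,4-diene with the C7=C14 methylene and the (E)-C9=C10 alkene, the α-branched alkyne favouring the branched isomer and no stereocentre being touched.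

Step 10
Reactants: 14 (2R,3E)-6-[(1S,5S)-5-(tert-butyldimethylsilyloxy)-4-(hydroxymethyl)cyclohex-3-en-1-yl]-2-methylhepta-3,6-diene-1,2-diol
Product: 15 [(4S,6S)-6-(tert-butyldimethylsilyloxy)-4-[(4E,6R)-6-hydroxy-6-methyl-7-(2-methylpropanoyloxy)hepta-1,4-dien-2-yl]cyclohex-1-en-1-yl]methyl 2-methylpropanoate
Conditions: i-PrCOCl (2.3 equiv), pyridine, DMAP (cat.), CH2Cl2, −20 → 0 °C
Reagents that add atoms: isobutyryl chloride, CC(C)C(=O)Cl
Why: DMAP-catalysed acylation should esterify the two primary alcohols only, since the tertiary alcohol is inert under these conditions and the secondary one is silylated.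

Step 11
Reactants: 15 [(4S,6S)-6-(tert-butyldimethylsilyloxy)-4-[(4E,6R)-6-hydroxy-6-methyl-7-(2-methylpropanoyloxy)hepta-1,4-dien-2-yl]cyclohex-1-en-1-yl]methyl 2-methylpropanoate
Product: 16 [(4S,6S)-6-hydroxy-4-[(4E,6R)-6-hydroxy-6-methyl-7-(2-methylpropanoyloxy)hepta-1,4-dien-2-yl]cyclohex-1-en-1-yl]methyl 2-methylpropanoate
Conditions: HF·pyridine, pyridine, THF, 0 °C → rt
Reagents that add atoms: none
Why: Buffered, non-basic fluoride desilylation should free the secondary allylic alcohol without 1,3-acyl migration from the neighbouring ester and without ionising the tertiary allylic alcohol.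

**Compound list**

1 | 4-(tert-butyldimethylsilyloxy)butanal | O=CCCCO[Si](C)(C)C(C)(C)C | starting material
2 | chloroprene (2-chlorobuta-1,3-diene) | C=CC(Cl)=C | starting material
3 | buta-1,3-dien-2-ylmagnesium chloride | C=CC(=C)[Mg]Cl | intermediate
4 | rac-7-(tert-butyldimethylsilyloxy)-3-methylidenehept-1-en-4-ol | C=CC(=C)C(O)CCCO[Si](C)(C)C(C)(C)C | intermediate
5 | (1S)-4-(tert-butyldimethylsilyloxy)-1-[(2R)-2-vinyloxiran-2-yl]butan-1-ol | C=C[C@@]1(CO1)[C@@H](O)CCCO[Si](C)(C)C(C)(C)C | intermediate
6 | (2R)-2-[(1S)-1,4-bis(tert-butyldimethylsilyloxy)butyl]-2-vinyloxirane | C=C[C@@]1(CO1)[C@@H](O[Si](C)(C)C(C)(C)C)CCCO[Si](C)(C)C(C)(C)C | intermediate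
7 | (4S)-4-(tert-butyldimethylsilyloxy)-4-[(2R)-2-vinyloxiran-2-yl]butan-1-ol | C=C[C@@]1(CO1)[C@@H](O[Si](C)(C)C(C)(C)C)CCCO | intermediate
8 | (4S)-4-(tert-butyldimethylsilyloxy)-4-[(2R)-2-vinyloxiran-2-yl]butanal | C=C[C@@]1(CO1)[C@@H](O[Si](C)(C)C(C)(C)C)CCC=O | intermediate
9 | (2S)-1-[(1E,4S)-4-(tert-butyldimethylsilyloxy)-4-[(2R)-2-vinyloxiran-2-yl]but-1-en-1-yl]-2-[diphenyl(trimethylsilyloxy)methyl]pyrrolidine (enamine) | C=C[C@@]1(CO1)[C@@H](O[Si](C)(C)C(C)(C)C)C/C=C/N1CCC[C@H]1C(c1ccccc1)(c1ccccc1)O[Si](C)(C)C | intermediate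
10 | (1S,5S)-5-(tert-butyldimethylsilyloxy)-4-(hydroxymethyl)cyclohex-3-ene-1-carbaldehyde | O=C[C@H]1CC=C(CO)[C@@H](O[Si](C)(C)C(C)(C)C)C1 | intermediate
11 | [(4S,6S)-6-(tert-butyldimethylsilyloxy)-4-ethynylcyclohex-1-en-1-yl]methanol | C#C[C@H]1CC=C(CO)[C@@H](O[Si](C)(C)C(C)(C)C)C1 | intermediate
12 | (S)-2-methylglycidol, [(2S)-2-methyloxiran-2-yl]methanol | C[C@]1(CO)CO1 | starting material
13 | (2R)-2-methylpent-4-ene-1,2-diol | C=CC[C@@](C)(O)CO | intermediate
14 | (2R,3E)-6-[(1S,5S)-5-(tert-butyldimethylsilyloxy)-4-(hydroxymethyl)cyclohex-3-en-1-yl]-2-methylhepta-3,6-diene-1,2-diol | C=C(C/C=C/[C@@](C)(O)CO)[C@H]1CC=C(CO)[C@@H](O[Si](C)(C)C(C)(C)C)C1 | intermediate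
15 | [(4S,6S)-6-(tert-butyldimethylsilyloxy)-4-[(4E,6R)-6-hydroxy-6-methyl-7-(2-methylpropanoyloxy)hepta-1,4-dien-2-yl]cyclohex-1-en-1-yl]methyl 2-methylpropanoate | C=C(C/C=C/[C@@](C)(O)COC(=O)C(C)C)[C@H]1CC=C(COC(=O)C(C)C)[C@@H](O[Si](C)(C)C(C)(C)C)C1 | intermediate
16 | [(4S,6S)-6-hydroxy-4-[(4E,6R)-6-hydroxy-6-methyl-7-(2-methylpropanoyloxy)hepta-1,4-dien-2-yl]cyclohex-1-en-1-yl]methyl 2-methylpropanoate | C=C(C/C=C/[C@@](C)(O)COC(=O)C(C)C)[C@H]1CC=C(COC(=O)C(C)C)[C@@H](O)C1 | target

Total step count: 11. Longest linear sequence: 10 steps (steps 1–7 and 9–11).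

**Steps most likely to fail**

Step 6. The hindered chiral amine has to override the substrate's own conformational preference (the C4 silyloxy group prefers the pseudoaxial position next to the substituted C3), so the enamine may be attacked on the wrong face and give the C6 epimer; reversible N-allylation of the amine may also slow turnover. The fallback replaces catalyst control by thermodynamic control through a bridged lactol. It sets out from 10, taken as whatever C6 mixture the cyclization delivers (pyrrolidine may then replace the chiral amine), and returns at 16. TBAF in THF removes the C4 silyl group. The cis-hydroxy aldehyde should close at once to the bridged lactol (1S,5S)-4-(hydroxymethyl)-6-oxabicyclo[3.2.1]oct-3-en-7-ol F2. The trans isomer (1R,5S)-5-hydroxy-4-(hydroxymethyl)cyclohex-3-ene-1-carbaldehyde F1 cannot bridge and is epimerised at C6 with DBU until it has drained into F2. Ohira–Bestmann homologation of F2 should give (1S,5S)-5-ethynyl-2-(hydroxymethyl)cyclohex-2-en-1-ol F3. The ruthenium coupling of F3 with 13 should give (2R,3E)-6-[(1S,5S)-5-hydroxy-4-(hydroxymethyl)cyclohex-3-en-1-yl]-2-methylhepta-3,6-diene-1,2-diol F4. Isobutyryl chloride with 2,4,6-collidine at −78 °C should then acylate only the two primary hydroxyls of F4 to give 16.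

Step 9. The ruthenacycle may form with eroded branched-over-linear regioselectivity, and the 1,2-diol or the allylic alcohol may sequester the catalyst. The fallback builds the same skipped diene by allylmetalation and cross-metathesis; it sets out from 11 and returns at 14. Indium-mediated Markovnikov allylation of 11 (allyl bromide, indium powder, THF) should give [(4S,6S)-6-(tert-butyldimethylsilyloxy)-4-(penta-1,4-dien-2-yl)cyclohex-1-en-1-yl]methanol F5. The partner (2R)-2-methylbut-3-ene-1,2-diol F6 is made from 12 with dimethylsulfonium methylide (trimethylsulfonium iodide, n-BuLi, THF). Cross-metathesis of F5 with F6 (second-generation Hoveyda–Grubbs catalyst, CH2Cl2, 40 °C) should engage only the monosubstituted alkene of F5 and give 14 with (E) geometry.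

Step 2. The kinetic resolution may run with a low selectivity factor, and the tertiary allylic epoxide may be opened by the Lewis acid during the long run at partial conversion. The fallback sets the carbinol centre by asymmetric C–C bond formation instead of resolution; it sets out from 1 and returns at 5. Chiral phosphoric acid-catalysed homoallenylboration of 1 with 2-(buta-2,3-dien-1-yl)-4,4,5,5-tetramethyl-1,3,2-dioxaborolane (BINOL-derived acid with 3,3'-bis(2,4,6-triisopropylphenyl) groups, enantiomer chosen for the (S)-carbinol, toluene, −30 °C) should give (4S)-7-(tert-butyldimethylsilyloxy)-3-methylidenehept-1-en-4-ol F7. F7 is then epoxidised to full conversion with the Ti(OiPr)4/L-(+)-diisopropyl tartrate/t-BuOOH system of step 2, now a matched and fast reaction, to give 5.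

Further compounds
F1 | step 6 | (1R,5S)-5-hydroxy-4-(hydroxymethyl)cyclohex-3-ene-1-carbaldehyde | O=C[C@@H]1CC=C(CO)[C@@H](O)C1
F2 | step 6 | (1S,5S)-4-(hydroxymethyl)-6-oxabicyclo[3.2.1]oct-3-en-7-ol (lactol, both anomers) | OCC1=CC[C@H]2C[C@@H]1OC2O
F3 | step 6 | (1S,5S)-5-ethynyl-2-(hydroxymethyl)cyclohex-2-en-1-ol | C#C[C@H]1CC=C(CO)[C@@H](O)C1
F4 | step 6 | (2R,3E)-6-[(1S,5S)-5-hydroxy-4-(hydroxymethyl)cyclohex-3-en-1-yl]-2-methylhepta-3,6-diene-1,2-diol | C=C(C/C=C/[C@@](C)(O)CO)[C@H]1CC=C(CO)[C@@H](O)C1
F5 | step 9 | [(4S,6S)-6-(tert-butyldimethylsilyloxy)-4-(penta-1,4-dien-2-yl)cyclohex-1-en-1-yl]methanol | C=CCC(=C)[C@H]1CC=C(CO)[C@@H](O[Si](C)(C)C(C)(C)C)C1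
F6 | step 9 | (2R)-2-methylbut-3-ene-1,2-diol | C=C[C@@](C)(O)CO
F7 | step 2 | (4S)-7-(tert-butyldimethylsilyloxy)-3-methylidenehept-1-en-4-ol | C=CC(=C)[C@@H](O)CCCO[Si](C)(C)C(C)(C)C
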